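**Retrosynthetic overview**

- Numbering used in the text: C1 = quaternary ring-fusion carbon (CH3); C2, C3 = CH2 of the five-membered ring A; C4 = carbinol carbon (OH, i-Pr); C5 = ring-fusion CH; C6 = ester-bearing carbon; C7=C8(CH3) = alkene; C9, C10 = the two CH2 of the seven-membered ring B.
- Disconnections: the anisoate ester (last step); then ring B at C9–C10, back to a cyclopentane in which C10 is an aldehyde hydrazone (aldehyde carbon used as a carbanion, N2 as traceless leaving group) and C7 carries an allylic carbonate (π-allyl C7–C8–C9); then C7–O/C8=C9 from a prenyl group (ene reaction); then C4–i-Pr, C5–C6 (aldol with prenal) and C1–CH3 (conjugate addition) on 3-(dimethoxymethyl)cyclopent-2-enone.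
- Enabling feature: in ring B the bond C9–C10 joins the free terminus of the allyl unit C7=C8(CH3)–C9, whose other end C7 sits next to oxygenated C6, to a CH2 on the quaternary carbon C1. C10 can therefore be carried as a non-enolisable aldehyde and C7 as the leaving-group carbon, and closure at C9 is the only closure that avoids a five-membered ring trans-fused to ring A.
- Ring order: ring A first (aldol condensation, step 2), ring B by the key step (step 11). The trans ring fusion is preset on ring A by the trans C5/C1 relationship; the bulky α-branched acetal at C1, the masked C10 aldehyde, is what makes that relationship controllable.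

Key step: step 11

Remark: the carbinol carbon next to the isopropenyl group in 15–19 and the diazene-bearing carbon of 20 arise as epimer mixtures that converge later, so their SMILES leave these centres open.
Remark: the ligand enantiomer in step 3 is the one that gives the (S) centre of 7; its antipode would give the enantiomeric series.
Remark: "Reactants" lists every numbered compound entering a step; unnumbered reagents that donate atoms stand on the reagent line.

**Route**

Step 1
Reactants: 1 2,2-dimethoxyacetaldehyde; 2 but-3-en-2-one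
Product: 3 1,1-dimethoxyhexane-2,5-dione
Conditions: 3-benzyl-5-(2-hydroxyethyl)-4-methylthiazolium chloride (10 mol%), Et3N, EtOH, 75 °C
Reagents that add atoms: none
Why: Stetter reaction, in which the thiazolium-derived acyl-anion equivalent of the non-enolisable aldehyde 1 adds 1,4 to the vinyl ketone to give the 1,4-diketone; no stereocentre is formed.

Step 2
Reactants: 3 1,1-dimethoxyhexane-2,5-dione
Product: 4 3-(dimethoxymethyl)cyclopent-2-en-1-one
Conditions: NaOH (2% aq.), EtOH, reflux
Reagents that add atoms: none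
Why: intramolecular aldol condensation of a 1,4-diketone, where only the methyl-ketone enolate attacking the acetal-flanked ketone can close a five-membered ring (the other enolates would close three-membered rings), and dehydration gives the β-substituted cyclopentenone.

Step 3
Reactants: 4 3-(dimethoxymethyl)cyclopent-2-en-1-one; 5 trimethylaluminium
Product: 7 (3S)-3-(dimethoxymethyl)-3-methylcyclopent-1-en-1-yl acetate, via aluminium enolate 6 (not isolated)
Conditions: 5 (1.5 equiv), CuTC (copper thiophene-2-carboxylate, monovalent copper, 5 mol%), chiral binaphthol-derived phosphoramidite ligand (10 mol%), Et2O, −30 °C; then Ac2O, −30 to 0 °C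
Reagents that add atoms: acetic anhydride CC(=O)OC(C)=O
Why: copper-catalysed asymmetric conjugate addition of a trialkylaluminium to a β-substituted cyclopentenone, in which the chiral ligand selects the enone face and sets the quaternary centre C1 as (S), and O-acetylation of the aluminium enolate fixes the enolate regiochemistry for the next step.

Step 4
Reactants: 7 (3S)-3-(dimethoxymethyl)-3-methylcyclopent-1-en-1-yl acetate; 8 3-methylbut-2-enal
Product: 11 (2S,3S)-3-(dimethoxymethyl)-2-[(1S)-1-hydroxy-3-methylbut-2-en-1-yl]-3-methylcyclopentan-1-one, via lithium enolate 9 (not isolated), via chlorozinc enolate 10 (not isolated)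
Conditions: MeLi (2.1 equiv), THF, 0 °C; ZnCl2, −78 °C; 8, −78 °C; aq. NH4Cl
Reagents that add atoms: none
Why: enol acetate cleavage gives the regiodefined enolate, which after transmetalation to zinc undergoes a Zimmerman–Traxler aldol addition; the aldehyde should approach C5 anti to the α-branched dimethoxymethyl group on the neighbouring quaternary carbon (C5/C1 trans) and the ring-locked E enolate in a chair should give the anti aldol (C6 S).

Step 5
Reactants: 11 (2S,3S)-3-(dimethoxymethyl)-2-[(1S)-1-hydroxy-3-methylbut-2-en-1-yl]-3-methylcyclopentan-1-one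
Product: 12 (2S,3S)-2-[(1S)-1-{[tert-butyl(dimethyl)silyl]oxy}-3-methylbut-2-en-1-yl]-3-(dimethoxymethyl)-3-methylcyclopentan-1-one
Conditions: TBSCl, imidazole, DMAP (cat.), DMF, 40 °C
Reagents that add atoms: tert-butyldimethylsilyl chloride CC(C)(C)[Si](C)(C)Cl
Why: silylation of the secondary alcohol under non-Lewis-acidic conditions, which spares the dimethyl acetal and blocks retro-aldol and elimination paths in the organometallic step.

Step 6
Reactants: 12 (2S,3S)-2-[(1S)-1-{[tert-butyl(dimethyl)silyl]oxy}-3-methylbut-2-en-1-yl]-3-(dimethoxymethyl)-3-methylcyclopentan-1-one; 13 isopropylmagnesium chloride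
Product: 14 (1R,2S,3S)-2-[(1S)-1-{[tert-butyl(dimethyl)silyl]oxy}-3-methylbut-2-en-1-yl]-3-(dimethoxymethyl)-3-methyl-1-(propan-2-yl)cyclopentan-1-ol
Conditions: 13 (3 equiv), anhydrous CeCl3 (3 equiv), THF, −78 to −20 °C; aq. NH4Cl
Reagents that add atoms: none
Why: organocerium 1,2-addition to a hindered ketone (low basicity suppresses enolisation and β-hydride reduction), with attack expected from the face anti to the C5 side chain and the pseudo-axial C1 methyl, so that the hydroxyl ends up cis to the side chain (C4 R).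

Step 7
Reactants: 14 (1R,2S,3S)-2-[(1S)-1-{[tert-butyl(dimethyl)silyl]oxy}-3-methylbut-2-en-1-yl]-3-(dimethoxymethyl)-3-methyl-1-(propan-2-yl)cyclopentan-1-ol
Product: 16 (1R,2S,3S)-2-[(1R,2RS)-1-{[tert-butyl(dimethyl)silyl]oxy}-2-hydroxy-3-methylbut-3-en-1-yl]-3-(dimethoxymethyl)-3-methyl-1-(propan-2-yl)cyclopentan-1-ol, via allylic hydroperoxide 15 (not isolated)
Conditions: O2, tetraphenylporphyrin (cat.), visible light, CH2Cl2, 0 °C; then PPh3
Reagents that add atoms: dioxygen O=O
Why: Schenck ene reaction of singlet oxygen with the trisubstituted alkene, in which oxygen should add at C7 and hydrogen be taken from a methyl of the gem-dimethyl end (the C6 hydrogen geminal to the silyloxy group is not abstracted), moving the alkene to C8=C9, followed by phosphine reduction of the hydroperoxide; the C7 configuration is irrelevant because C7 becomes sp2 in step 11.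

Step 8
Reactants: 16 (1R,2S,3S)-2-[(1R,2RS)-1-{[tert-butyl(dimethyl)silyl]oxy}-2-hydroxy-3-methylbut-3-en-1-yl]-3-(dimethoxymethyl)-3-methyl-1-(propan-2-yl)cyclopentan-1-ol
Product: 17 (1R,2RS)-1-{[tert-butyl(dimethyl)silyl]oxy}-1-[(1S,2R,5S)-5-(dimethoxymethyl)-2-hydroxy-5-methyl-2-(propan-2-yl)cyclopentyl]-3-methylbut-3-en-2-yl methyl carbonate
Conditions: ClCO2Me, pyridine, DMAP (cat.), CH2Cl2, 0 °C
Reagents that add atoms: methyl chloroformate COC(=O)Cl
Why: acylation of the secondary allylic alcohol with a chloroformate, the tertiary alcohol being too hindered to react.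

Step 9
Reactants: 17 (1R,2RS)-1-{[tert-butyl(dimethyl)silyl]oxy}-1-[(1S,2R,5S)-5-(dimethoxymethyl)-2-hydroxy-5-methyl-2-(propan-2-yl)cyclopentyl]-3-methylbut-3-en-2-yl methyl carbonate
Product: 18 (1R,2RS)-1-{[tert-butyl(dimethyl)silyl]oxy}-1-[(1S,2R,5S)-5-formyl-2-hydroxy-5-methyl-2-(propan-2-yl)cyclopentyl]-3-methylbut-3-en-2-yl methyl carbonate
Conditions: PPTS (cat.), acetone–H2O (10:1), 45 °C
Reagents that add atoms: water O
Why: mild acid-catalysed hydrolysis of the dimethyl acetal to the non-enolisable aldehyde, which should leave the silyl ether and the carbonate intact; the tertiary hydroxyl is trans to the formyl group and cannot form a lactol.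

Step 10
Reactants: 18 (1R,2RS)-1-{[tert-butyl(dimethyl)silyl]oxy}-1-[(1S,2R,5S)-5-formyl-2-hydroxy-5-methyl-2-(propan-2-yl)cyclopentyl]-3-methylbut-3-en-2-yl methyl carbonate
Product: 19 (1R,2RS)-1-{[tert-butyl(dimethyl)silyl]oxy}-1-{(1S,2R,5S)-5-[(E)-hydrazinylidenemethyl]-2-hydroxy-5-methyl-2-(propan-2-yl)cyclopentyl}-3-methylbut-3-en-2-yl methyl carbonate
Conditions: N2H4·H2O (5 equiv), EtOH, 0 °C to rt
Reagents that add atoms: hydrazine NN
Why: condensation of the aldehyde with excess hydrazine to the N-unsubstituted hydrazone; the excess suppresses azine formation and the hindered alkyl carbonate should be much slower toward hydrazine than the aldehyde.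

Step 11
Reactants: 19 (1R,2RS)-1-{[tert-butyl(dimethyl)silyl]oxy}-1-{(1S,2R,5S)-5-[(E)-hydrazinylidenemethyl]-2-hydroxy-5-methyl-2-(propan-2-yl)cyclopentyl}-3-methylbut-3-en-2-yl methyl carbonate
Product: 21 (3R,3aS,4S,8aS)-4-{[tert-butyl(dimethyl)silyl]oxy}-6,8a-dimethyl-3-(propan-2-yl)-1,2,3,3a,4,7,8,8a-octahydroazulen-3-ol, via alkyl diazene 20 (not isolated)
Conditions: Pd(PPh3)4 (5 mol%), degassed THF (0.01 M), 50 °C
Reagents that add atoms: none
Why: Proposed new method: Pd(PPh3)4 ionises the secondary allylic carbonate of 19 (loss of CO2 and methoxide) to a 2-methyl-π-allyl palladium complex spanning C7–C8–C9, the methoxide deprotonates the NH2 of the hydrazone, and the resulting hydrazonide, a carbanion surrogate at C10, attacks the allyl terminus C9 to give the monoalkyl diazene 20, which loses N2 in a Wolff–Kishner-type collapse and leaves C10 as CH2. The closest known reactions are the palladium-catalysed allylic alkylation with N-unsubstituted aldehyde hydrazones as alkyl carbanion equivalents (intermolecular, mostly aryl aldehydes) and the [3,3] shift of N-allylhydrazones that ends with loss of N2; new here are the aliphatic α-quaternary hydrazone and the intramolecular medium-ring setting. The seven-membered ring closes by attack at the distal allyl terminus, so that all three allyl carbons enter the ring and the alkene ends up as C7=C8, cis by necessity, which the 2-methyl-allyl complex can reach through its anti isomer by π-σ-π interchange. No stereocentre is created: C1, C4, C5 and C6 are untouched, the C7 centre of the epimer mixture is erased, and the trans ring fusion follows from the trans C5/C1 substitution already present on ring A. The step needs C9 over C7 selectivity and C over N selectivity: attack at C7 would give a cyclopentane trans-fused to ring A (a strained trans-bicyclo[3.3.0]octane) at the more hindered terminus, and N-allylation is expected to be reversible under zerovalent palladium whereas C–C bond formation is made irreversible by loss of N2. High dilution suppresses intermolecular allylation, and because C10 has no α-hydrogen the ene-hydrazine side path of the hydrazone is closed.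

Step 12
Reactants: 21 (3R,3aS,4S,8aS)-4-{[tert-butyl(dimethyl)silyl]oxy}-6,8a-dimethyl-3-(propan-2-yl)-1,2,3,3a,4,7,8,8a-octahydroazulen-3-ol
Product: 22 (3R,3aS,4S,8aS)-6,8a-dimethyl-3-(propan-2-yl)-1,2,3,3a,4,7,8,8a-octahydroazulene-3,4-diol
Conditions: TBAF, THF, rt
Reagents that add atoms: none
Why: fluoride-mediated cleavage of the silyl ether, which frees the secondary allylic alcohol without touching any stereocentre.

Step 13
Reactants: 22 (3R,3aS,4S,8aS)-6,8a-dimethyl-3-(propan-2-yl)-1,2,3,3a,4,7,8,8a-octahydroazulene-3,4-diol; 23 4-methoxybenzoyl chloride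
Product: 24 (3R,3aS,4S,8aS)-3-hydroxy-6,8a-dimethyl-3-(propan-2-yl)-1,2,3,3a,4,7,8,8a-octahydroazulen-4-yl 4-methoxybenzoate
Conditions: 23, DMAP, pyridine, CH2Cl2, rt to 40 °C
Reagents that add atoms: none
Why: DMAP-catalysed acylation (esterification with an acid chloride) of the secondary allylic alcohol, the tertiary alcohol being unreactive under these conditions.

**Compound list**

1 | 2,2-dimethoxyacetaldehyde | COC(OC)C=O | starting material
2 | but-3-en-2-one | CC(=O)C=C | starting material
3 | 1,1-dimethoxyhexane-2,5-dione | COC(OC)C(=O)CCC(C)=O | intermediate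
4 | 3-(dimethoxymethyl)cyclopent-2-en-1-one | COC(OC)C1=CC(=O)CC1 | intermediate
5 | trimethylaluminium | C[Al](C)C | starting material
6 | dimethyl{[(3S)-3-(dimethoxymethyl)-3-methylcyclopent-1-en-1-yl]oxy}aluminium (aluminium enolate, not isolated) | C1=C(O[Al](C)C)CC[C@]1(C)C(OC)OC | intermediate
7 | (3S)-3-(dimethoxymethyl)-3-methylcyclopent-1-en-1-yl acetate | C1=C(OC(C)=O)CC[C@]1(C)C(OC)OC | intermediate
8 | 3-methylbut-2-enal | CC(C)=CC=O | starting material
9 | lithium (3S)-3-(dimethoxymethyl)-3-methylcyclopent-1-en-1-olate (not isolated) | C1=C(O[Li])CC[C@]1(C)C(OC)OC | intermediate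
10 | chlorozinc (3S)-3-(dimethoxymethyl)-3-methylcyclopent-1-en-1-olate (not isolated) | C1=C(O[Zn]Cl)CC[C@]1(C)C(OC)OC | intermediate
11 | (2S,3S)-3-(dimethoxymethyl)-2-[(1S)-1-hydroxy-3-methylbut-2-en-1-yl]-3-methylcyclopentan-1-one | O[C@@H](C=C(C)C)[C@H]1C(=O)CC[C@]1(C)C(OC)OC | intermediate
12 | (2S,3S)-2-[(1S)-1-{[tert-butyl(dimethyl)silyl]oxy}-3-methylbut-2-en-1-yl]-3-(dimethoxymethyl)-3-methylcyclopentan-1-one | CC(C)(C)[Si](C)(C)O[C@@H](C=C(C)C)[C@H]1C(=O)CC[C@]1(C)C(OC)OC | intermediate
13 | isopropylmagnesium chloride | CC(C)[Mg]Cl | starting material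
14 | (1R,2S,3S)-2-[(1S)-1-{[tert-butyl(dimethyl)silyl]oxy}-3-methylbut-2-en-1-yl]-3-(dimethoxymethyl)-3-methyl-1-(propan-2-yl)cyclopentan-1-ol | CC(C)(C)[Si](C)(C)O[C@@H](C=C(C)C)[C@H]1[C@](O)(C(C)C)CC[C@]1(C)C(OC)OC | intermediate
15 | (1R,2S,3S)-2-[(1R,2RS)-1-{[tert-butyl(dimethyl)silyl]oxy}-2-hydroperoxy-3-methylbut-3-en-1-yl]-3-(dimethoxymethyl)-3-methyl-1-(propan-2-yl)cyclopentan-1-ol (not isolated) | CC(C)(C)[Si](C)(C)O[C@@H](C(OO)C(C)=C)[C@H]1[C@](O)(C(C)C)CC[C@]1(C)C(OC)OC | intermediate
16 | (1R,2S,3S)-2-[(1R,2RS)-1-{[tert-butyl(dimethyl)silyl]oxy}-2-hydroxy-3-methylbut-3-en-1-yl]-3-(dimethoxymethyl)-3-methyl-1-(propan-2-yl)cyclopentan-1-ol | CC(C)(C)[Si](C)(C)O[C@@H](C(O)C(C)=C)[C@H]1[C@](O)(C(C)C)CC[C@]1(C)C(OC)OC | intermediate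
17 | (1R,2RS)-1-{[tert-butyl(dimethyl)silyl]oxy}-1-[(1S,2R,5S)-5-(dimethoxymethyl)-2-hydroxy-5-methyl-2-(propan-2-yl)cyclopentyl]-3-methylbut-3-en-2-yl methyl carbonate | CC(C)(C)[Si](C)(C)O[C@@H](C(OC(=O)OC)C(C)=C)[C@H]1[C@](O)(C(C)C)CC[C@]1(C)C(OC)OC | intermediate
18 | (1R,2RS)-1-{[tert-butyl(dimethyl)silyl]oxy}-1-[(1S,2R,5S)-5-formyl-2-hydroxy-5-methyl-2-(propan-2-yl)cyclopentyl]-3-methylbut-3-en-2-yl methyl carbonate | CC(C)(C)[Si](C)(C)O[C@@H](C(OC(=O)OC)C(C)=C)[C@H]1[C@](O)(C(C)C)CC[C@]1(C)C=O | intermediate
19 | (1R,2RS)-1-{[tert-butyl(dimethyl)silyl]oxy}-1-{(1S,2R,5S)-5-[(E)-hydrazinylidenemethyl]-2-hydroxy-5-methyl-2-(propan-2-yl)cyclopentyl}-3-methylbut-3-en-2-yl methyl carbonate | CC(C)(C)[Si](C)(C)O[C@@H](C(OC(=O)OC)C(C)=C)[C@H]1[C@](O)(C(C)C)CC[C@]1(C)/C=N/N | intermediate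
20 | (3R,3aS,4S,8RS,8aS)-4-{[tert-butyl(dimethyl)silyl]oxy}-8-diazenyl-6,8a-dimethyl-3-(propan-2-yl)-1,2,3,3a,4,7,8,8a-octahydroazulen-3-ol (alkyl diazene, not isolated) | CC(C)(C)[Si](C)(C)O[C@H]1C=C(C)CC(N=N)[C@@]2(C)CC[C@@](O)(C(C)C)[C@H]12 | intermediate
21 | (3R,3aS,4S,8aS)-4-{[tert-butyl(dimethyl)silyl]oxy}-6,8a-dimethyl-3-(propan-2-yl)-1,2,3,3a,4,7,8,8a-octahydroazulen-3-ol | CC(C)(C)[Si](C)(C)O[C@H]1C=C(C)CC[C@@]2(C)CC[C@@](O)(C(C)C)[C@H]12 | intermediate
22 | (3R,3aS,4S,8aS)-6,8a-dimethyl-3-(propan-2-yl)-1,2,3,3a,4,7,8,8a-octahydroazulene-3,4-diol | O[C@H]1C=C(C)CC[C@@]2(C)CC[C@@](O)(C(C)C)[C@H]12 | intermediate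
23 | 4-methoxybenzoyl chloride | COc1ccc(C(=O)Cl)cc1 | starting material
24 | (3R,3aS,4S,8aS)-3-hydroxy-6,8a-dimethyl-3-(propan-2-yl)-1,2,3,3a,4,7,8,8a-octahydroazulen-4-yl 4-methoxybenzoate | COc1ccc(C(=O)O[C@H]2C=C(C)CC[C@@]3(C)CC[C@@](O)(C(C)C)[C@H]23)cc1 | target

**Totals**

Total step count: 13. Longest linear sequence: 13 steps (1 to 24).

**Steps most likely to fail, with fallbacks**

1. Step 11 (proposed new method). The hydrazonide may be allylated on nitrogen without return, the allyl complex may collapse to a diene by β-hydride elimination before the hindered carbon nucleophile engages, or the hydrazone may simply be reduced. The fallback uses known chemistry: it sets out from 18 and comes back at 21. Treating 18 with catalytic Pd(PPh3)4 and Et2Zn in THF turns the allylic carbonate into a nucleophilic allylzinc, which adds to the aldehyde and closes ring B at the same bond (the seven-membered closure again being the only unstrained one), giving (3R,3aS,4S,8RS,8aS)-4-{[tert-butyl(dimethyl)silyl]oxy}-6,8a-dimethyl-3-(propan-2-yl)-1,2,3,3a,4,7,8,8a-octahydroazulene-3,8-diol F1. The extra secondary hydroxyl is then removed by Barton–McCombie deoxygenation: phenyl chlorothionoformate, pyridine and DMAP give the O-phenyl thionocarbonate of F1 at the C8 hydroxyl F2, and Bu3SnH with AIBN in toluene at 100 °C gives 21.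

2. Step 3. The bulky, Lewis-basic acetal at the β-carbon may slow the conjugate addition or erode face selection, or the aluminium reagent may cleave the acetal. The fallback sets out from 4 and comes back at 7. CBS reduction of 4 (BH3·SMe2, (R)-methyl oxazaborolidine) gives (1S)-3-(dimethoxymethyl)cyclopent-2-en-1-ol F3. Hydroxyl-directed Simmons–Smith cyclopropanation (Et2Zn, CH2I2) gives (1R,2S,5R)-5-(dimethoxymethyl)bicyclo[3.1.0]hexan-2-ol F4. Dess–Martin oxidation gives (1R,5R)-5-(dimethoxymethyl)bicyclo[3.1.0]hexan-2-one F5. Reduction with Li in liquid NH3 cleaves the external cyclopropane bond, so that the cyclopropane CH2 becomes the C1 methyl and the same regiodefined enolate results; acetylation with Ac2O gives 7.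

3. Step 6. Enolisation or β-hydride reduction may outrun addition at the hindered ketone, or the nucleophile may enter from the wrong face. The fallback sets out from 12 and comes back at 14. Isopropenylmagnesium bromide with CeCl3 (a smaller sp2 nucleophile without β-hydrogens) gives (1S,2S,3S)-2-[(1S)-1-{[tert-butyl(dimethyl)silyl]oxy}-3-methylbut-2-en-1-yl]-3-(dimethoxymethyl)-3-methyl-1-(prop-1-en-2-yl)cyclopentan-1-ol F6. Hydrogenation with RhCl(PPh3)3 in benzene should saturate the 1,1-disubstituted alkene in preference to the trisubstituted one and give 14.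

Further compounds
F1 | step 11 | (3R,3aS,4S,8RS,8aS)-4-{[tert-butyl(dimethyl)silyl]oxy}-6,8a-dimethyl-3-(propan-2-yl)-1,2,3,3a,4,7,8,8a-octahydroazulene-3,8-diol | CC(C)(C)[Si](C)(C)O[C@H]1C=C(C)CC(O)[C@@]2(C)CC[C@@](O)(C(C)C)[C@H]12
F2 | step 11 | O-phenyl thionocarbonate of F1 at the C8 hydroxyl | CC(C)(C)[Si](C)(C)O[C@H]1C=C(C)CC(OC(=S)Oc3ccccc3)[C@@]2(C)CC[C@@](O)(C(C)C)[C@H]12
F3 | step 3 | (1S)-3-(dimethoxymethyl)cyclopent-2-en-1-ol | O[C@H]1CCC(C(OC)OC)=C1
F4 | step 3 | (1R,2S,5R)-5-(dimethoxymethyl)bicyclo[3.1.0]hexan-2-ol | O[C@H]1CC[C@@]2(C(OC)OC)C[C@@H]12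
F5 | step 3 | (1R,5R)-5-(dimethoxymethyl)bicyclo[3.1.0]hexan-2-one | O=C1CC[C@@]2(C(OC)OC)C[C@@H]12
F6 | step 6 | (1S,2S,3S)-2-[(1S)-1-{[tert-butyl(dimethyl)silyl]oxy}-3-methylbut-2-en-1-yl]-3-(dimethoxymethyl)-3-methyl-1-(prop-1-en-2-yl)cyclopentan-1-ol | CC(C)(C)[Si](C)(C)O[C@@H](C=C(C)C)[C@H]1[C@](O)(C(C)=C)CC[C@]1(C)C(OC)OC
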